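**Plan**
- Retrosynthesis: the C4 carbonyl is traced back to a 4‑methoxy group and the three phenols to silyl ethers; ring C is then cut at O1–C2 and C3–C4 in one operation.
- This cut is possible because O1–C8a–C4a–C4 (ring A with its phenolic oxygen and benzylic carbon) is the oxadiene of an ortho‑quinone methide, and C2–C3 with ring B is a para‑oxygenated styrene.
- Forward: the ring A salicylaldehyde comes from 2,4,6‑trihydroxybenzaldehyde by double C‑prenylation and bis‑silylation; the ring B styrene comes from 5‑iodovanillin by silylation, Stille prenylation and Wittig methylenation.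
- The two aromatic pieces and trimethyl orthoformate are joined in one [4+2] step that closes ring C, the only ring formed; then 4‑OMe → 4‑OH → C4=O and desilylation.
- Stereochemistry: C2 (S), the only stereocentre of the target, is set in the cycloaddition by the chiral counter‑anion of a confined Brønsted acid; C4 is transient, and the endgame avoids base so that C2 is not scrambled.

Key step: step 6

Remarks: TBS = tert‑butyldimethylsilyl and prenyl = 3‑methylbut‑2‑en‑1‑yl; flavan numbering is used. The C4 configuration of 13 is of no consequence because C4 becomes the carbonyl; the cis isomer is drawn as the expected endo product. The hand of the catalyst that delivers 2S cannot be predicted and is to be assigned in a test reaction.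

Step 1
Reactants: 1 2,4,6‑trihydroxybenzaldehyde; 2 prenyl bromide
Product: 3 2,4,6‑trihydroxy‑3,5‑diprenylbenzaldehyde
Conditions: 2 (2.2 equiv), aq KOH (10%), 0 °C → rt; chromatography
Reagents that add atoms: none
Why: C‑alkylation of the ambident phloroglucinol‑type phenoxide, in which water hydrogen‑bonds the oxygen centres so that the only free ring carbons C3 and C5 attack the allylic bromide, with mono‑ and gem‑diprenylated by‑products removed by chromatography.

Step 2
Reactants: 3 2,4,6‑trihydroxy‑3,5‑diprenylbenzaldehyde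
Product: 4 4,6‑bis(TBS‑oxy)‑2‑hydroxy‑3,5‑diprenylbenzaldehyde
Conditions: TBSCl (2.2 equiv), imidazole, DMF, 0 °C → rt
Reagents that add atoms: tert‑butyldimethylsilyl chloride, CC(C)(C)[Si](C)(C)Cl
Why: Phenol silylation (silyl ether formation) takes the para hydroxyl and the ortho hydroxyl that is not hydrogen‑bonded to the formyl oxygen, while the chelated ortho hydroxyl stays free, and since the two ortho hydroxyls of 3 are equivalent by symmetry a single bis‑silyl ether should result.

Step 3
Reactants: 5 5‑iodovanillin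
Product: 6 4‑(TBS‑oxy)‑3‑iodo‑5‑methoxybenzaldehyde
Conditions: TBSCl, imidazole, DMF, rt
Reagents that add atoms: tert‑butyldimethylsilyl chloride, CC(C)(C)[Si](C)(C)Cl
Why: Phenol silylation (silyl ether formation) of the only hydroxyl group masks the acidic phenol for the coupling, the ylide chemistry and the acid‑catalysed key step.

Step 4
Reactants: 6 4‑(TBS‑oxy)‑3‑iodo‑5‑methoxybenzaldehyde; 7 tributyl(prenyl)stannane (commercial)
Product: 8 4‑(TBS‑oxy)‑3‑methoxy‑5‑prenylbenzaldehyde
Conditions: 7 (1.3 equiv), Pd(PPh3)4 (5 mol%), toluene, 100 °C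
Reagents that add atoms: none
Why: Stille cross‑coupling, in which oxidative addition of the aryl iodide to zerovalent palladium, prenyl transfer from tin and reductive elimination at the less substituted allyl terminus should give the linear prenyl arene, while the neutral conditions leave the aldehyde and the aryl silyl ether untouched.

Step 5
Reactants: 8 4‑(TBS‑oxy)‑3‑methoxy‑5‑prenylbenzaldehyde
Product: 9 4‑(TBS‑oxy)‑3‑methoxy‑5‑prenylstyrene
Conditions: Ph3PCH3Br, n‑BuLi, THF, 0 °C; then 8, 0 °C → rt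
Reagents that add atoms: methyltriphenylphosphonium bromide, C[P+](c1ccccc1)(c1ccccc1)c1ccccc1.[Br-]
Why: Wittig methylenation of a non‑enolisable aryl aldehyde, with the ylide preformed so that no free alkoxide is present to attack the aryl silyl ether.

Step 6
Reactants: 4 4,6‑bis(TBS‑oxy)‑2‑hydroxy‑3,5‑diprenylbenzaldehyde; 9 4‑(TBS‑oxy)‑3‑methoxy‑5‑prenylstyrene; 10 trimethyl orthoformate
Product: 13 (2S,4S)‑2,4‑cis‑4‑methoxy‑5,7‑bis(TBS‑oxy)‑6,8‑diprenyl‑2‑[4‑(TBS‑oxy)‑3‑methoxy‑5‑prenylphenyl]chromane, via dimethyl acetal 11 (not isolated), via methoxy ortho‑quinone methide 12 (not isolated)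
Conditions: confined chiral BINOL‑derived imidodiphosphorimidate (IDPi) Brønsted acid (5 mol%; 3,3'‑aryl and N‑sulfonyl groups and catalyst hand chosen by screening), 10 (1.5 equiv), 9 (1.3 equiv, slow addition), 5 Å MS, toluene, −40 → −20 °C
Reagents that add atoms: none
Why: Proposed new method: acid‑catalysed acetal exchange between 4 and 10 gives acetal 11, which loses methanol to the O‑protonated 4‑methoxy ortho‑quinone methide 12, held as an ion pair with the confined chiral anion; the terminal CH2 of styrene 9 attacks C4 while O1 collapses on the developing para‑silyloxybenzylic cation at C2, an asynchronous inverse‑demand oxa‑[4+2] (hetero‑Diels–Alder) cycloaddition. The closest known reaction types are the achiral‑acid three‑component union of salicylaldehydes, orthoformates and styrenes to racemic 4‑alkoxyflavans and the confined‑acid‑catalysed enantioselective intramolecular [4+2] reactions of the same transient quinone methides, here carried over to an intermolecular styrene partner. Ring C is closed by this [4+2] cycloaddition through a six‑membered transition state, C3–C4 forming ahead of O1–C2. C2 is set by the chiral anion, which shields one face of the ion‑paired heterodiene and thereby fixes which face of the styrene is attacked, given the endo approach of ring B (2,4‑cis); C4 is removed later. Regiochemistry needs O1 on C2 and is secured by the cation‑stabilising para‑silyloxy ring B; chemoselectivity needs the styrene to react ahead of the three prenyl alkenes and is secured by its higher nucleophilicity, its unhindered CH2 terminus, the absence of a prenyl group ortho to the formyl carbon, and an acidity and temperature low enough to leave the ortho‑prenylphenol of 4 uncyclised.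

Step 7
Reactants: 13 (2S,4S)‑4‑methoxyflavan
Product: 14 (2S)‑5,7‑bis(TBS‑oxy)‑6,8‑diprenyl‑2‑[4‑(TBS‑oxy)‑3‑methoxy‑5‑prenylphenyl]chroman‑4‑ol (C4 epimer mixture)
Conditions: PPTS (0.2 equiv), THF/H2O (4:1), rt → 40 °C
Reagents that add atoms: water, O
Why: Acid‑catalysed SN1 solvolysis of a benzylic ether, in which the C4–OMe bond ionises readily because the cation is stabilised by O1 and the 5‑ and 7‑silyloxy groups of ring A and is captured by water, while the much less ionisable C2–O1 bond and the aryl silyl ethers should survive this mild acid and the C4 epimer mixture is irrelevant.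

Step 8
Reactants: 14 (2S)‑flavan‑4‑ol
Product: 15 (2S)‑5,7‑bis(TBS‑oxy)‑6,8‑diprenyl‑2‑[4‑(TBS‑oxy)‑3‑methoxy‑5‑prenylphenyl]chroman‑4‑one
Conditions: Dess–Martin periodinane, NaHCO3, CH2Cl2, 0 °C → rt
Reagents that add atoms: none
Why: Dess–Martin oxidation of the secondary benzylic alcohol under bicarbonate buffering should give the ketone without acid or base able to ionise C4, open ring C by retro‑oxa‑Michael reaction or touch the alkenes and silyl ethers, so C2 is retained.

Step 9
Reactants: 15 (2S)‑tris‑silyl flavanone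
Product: 16 (2S)‑5,7‑dihydroxy‑2‑[4‑hydroxy‑3‑methoxy‑5‑prenylphenyl]‑6,8‑diprenylchroman‑4‑one (target)
Conditions: TBAF (3.3 equiv), AcOH (3.5 equiv), THF, 0 °C
Reagents that add atoms: none
Why: Fluoride‑mediated desilylation of the three aryl silyl ethers, buffered with acetic acid so that the liberated phenoxides are protonated at once and the base‑induced ring opening of the flavanone to the chalcone, which would racemise C2, is suppressed.

**Compound list**
1 | 2,4,6‑trihydroxybenzaldehyde | O=Cc1c(O)cc(O)cc1O | starting material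
2 | prenyl bromide (1‑bromo‑3‑methylbut‑2‑ene) | CC(C)=CCBr | starting material
3 | 2,4,6‑trihydroxy‑3,5‑bis(3‑methylbut‑2‑en‑1‑yl)benzaldehyde | O=Cc1c(O)c(CC=C(C)C)c(O)c(CC=C(C)C)c1O | intermediate
4 | 4,6‑bis(tert‑butyldimethylsilyloxy)‑2‑hydroxy‑3,5‑bis(3‑methylbut‑2‑en‑1‑yl)benzaldehyde | O=Cc1c(O)c(CC=C(C)C)c(O[Si](C)(C)C(C)(C)C)c(CC=C(C)C)c1O[Si](C)(C)C(C)(C)C | intermediate
5 | 5‑iodovanillin (4‑hydroxy‑3‑iodo‑5‑methoxybenzaldehyde) | COc1cc(C=O)cc(I)c1O | starting material
6 | 4‑(tert‑butyldimethylsilyloxy)‑3‑iodo‑5‑methoxybenzaldehyde | COc1cc(C=O)cc(I)c1O[Si](C)(C)C(C)(C)C | intermediate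
7 | tributyl(3‑methylbut‑2‑en‑1‑yl)stannane | CCCC[Sn](CCCC)(CCCC)CC=C(C)C | starting material
8 | 4‑(tert‑butyldimethylsilyloxy)‑3‑methoxy‑5‑(3‑methylbut‑2‑en‑1‑yl)benzaldehyde | COc1cc(C=O)cc(CC=C(C)C)c1O[Si](C)(C)C(C)(C)C | intermediate
9 | 4‑(tert‑butyldimethylsilyloxy)‑3‑methoxy‑5‑(3‑methylbut‑2‑en‑1‑yl)styrene | C=Cc1cc(OC)c(O[Si](C)(C)C(C)(C)C)c(CC=C(C)C)c1 | intermediate
10 | trimethyl orthoformate | COC(OC)OC | starting material
11 | 3,5‑bis(tert‑butyldimethylsilyloxy)‑2‑(dimethoxymethyl)‑4,6‑bis(3‑methylbut‑2‑en‑1‑yl)phenol (dimethyl acetal of 4; formed in the flask, not isolated) | COC(OC)c1c(O)c(CC=C(C)C)c(O[Si](C)(C)C(C)(C)C)c(CC=C(C)C)c1O[Si](C)(C)C(C)(C)C | intermediate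
12 | 3,5‑bis(tert‑butyldimethylsilyloxy)‑6‑(methoxymethylidene)‑2,4‑bis(3‑methylbut‑2‑en‑1‑yl)cyclohexa‑2,4‑dien‑1‑one (4‑methoxy ortho‑quinone methide, neutral form of the ion‑paired cation; alkene geometry not assigned; not isolated) | COC=C1C(=O)C(CC=C(C)C)=C(O[Si](C)(C)C(C)(C)C)C(CC=C(C)C)=C1O[Si](C)(C)C(C)(C)C | intermediate
13 | (2S,4S)‑5,7‑bis(tert‑butyldimethylsilyloxy)‑2‑[4‑(tert‑butyldimethylsilyloxy)‑3‑methoxy‑5‑(3‑methylbut‑2‑en‑1‑yl)phenyl]‑4‑methoxy‑6,8‑bis(3‑methylbut‑2‑en‑1‑yl)chromane (2,4‑cis) | COc1cc([C@@H]2C[C@H](OC)c3c(O[Si](C)(C)C(C)(C)C)c(CC=C(C)C)c(O[Si](C)(C)C(C)(C)C)c(CC=C(C)C)c3O2)cc(CC=C(C)C)c1O[Si](C)(C)C(C)(C)C | intermediate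
14 | (2S)‑5,7‑bis(tert‑butyldimethylsilyloxy)‑2‑[4‑(tert‑butyldimethylsilyloxy)‑3‑methoxy‑5‑(3‑methylbut‑2‑en‑1‑yl)phenyl]‑6,8‑bis(3‑methylbut‑2‑en‑1‑yl)chroman‑4‑ol (mixture of C4 epimers) | COc1cc([C@@H]2CC(O)c3c(O[Si](C)(C)C(C)(C)C)c(CC=C(C)C)c(O[Si](C)(C)C(C)(C)C)c(CC=C(C)C)c3O2)cc(CC=C(C)C)c1O[Si](C)(C)C(C)(C)C | intermediate
15 | (2S)‑5,7‑bis(tert‑butyldimethylsilyloxy)‑2‑[4‑(tert‑butyldimethylsilyloxy)‑3‑methoxy‑5‑(3‑methylbut‑2‑en‑1‑yl)phenyl]‑6,8‑bis(3‑methylbut‑2‑en‑1‑yl)chroman‑4‑one | COc1cc([C@@H]2CC(=O)c3c(O[Si](C)(C)C(C)(C)C)c(CC=C(C)C)c(O[Si](C)(C)C(C)(C)C)c(CC=C(C)C)c3O2)cc(CC=C(C)C)c1O[Si](C)(C)C(C)(C)C | intermediate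
16 | (2S)‑5,7‑dihydroxy‑2‑[4‑hydroxy‑3‑methoxy‑5‑(3‑methylbut‑2‑en‑1‑yl)phenyl]‑6,8‑bis(3‑methylbut‑2‑en‑1‑yl)chroman‑4‑one | COc1cc([C@@H]2CC(=O)c3c(O)c(CC=C(C)C)c(O)c(CC=C(C)C)c3O2)cc(CC=C(C)C)c1O | target

**Count**
Total steps: 9. Longest linear sequence: 7 (steps 3, 4, 5, 6, 7, 8, 9, from 5‑iodovanillin).

**Steps most likely to fail**

Step 6. The intermolecular cycloaddition may proceed with poor facial selectivity at C2, or catalyst control may be lost to an unselective background reaction. Further possible losses are cationic oligomerisation of the styrene, acid‑induced cyclisation of the ortho‑prenylphenol onto its alkene, and re‑ionisation of the product at C4 with capture of a second styrene. Fallback, setting out from 4, 9 and 10 and returning at 15: the union is run with an achiral acid (camphorsulfonic acid or catalytic TfOH, CH2Cl2, low temperature), the known racemic three‑component synthesis of 4‑alkoxyflavans, to give the racemic 2,4‑cis‑4‑methoxyflavan F1. Hydrolysis as in step 7 gives the racemic flavan‑4‑ol F2, and Dess–Martin oxidation as in step 8 gives the racemic tris‑silyl flavanone F3, which has C2 as its only stereocentre. Preparative chromatography on a polysaccharide‑based chiral stationary phase separates the (2S)‑enantiomer, which is 15, from the (2R)‑flavanone F4; stereochemistry then comes from resolution and not from catalyst control.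

Step 7. Ionisation at C4 may be followed by loss of H3 to give the flav‑3‑ene instead of capture by water, or prolonged acid may open the C2–O1 bond and erode the configuration at C2. Fallback, setting out from 13 and returning directly at 15 with no new isolated compound: oxidative cleavage of the benzylic methyl ether with DDQ in CH2Cl2/pH 7 buffer at 0 °C. Hydride abstraction from C4 gives a methoxy‑stabilised oxocarbenium ion, which is hydrated and loses methanol to give the ketone, so the flavan‑4‑ol and its acid treatment are bypassed.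

Step 4. Prenyl transfer may occur with allylic transposition to the 1,1‑dimethylallyl isomer, or a palladium hydride may move the prenyl double bond into conjugation with the ring. Fallback, setting out from 6 and returning at 8: Stille coupling with allyltributylstannane (Pd(PPh3)4, toluene, 100 °C), which has no regiochemical ambiguity, gives 3‑allyl‑4‑(TBS‑oxy)‑5‑methoxybenzaldehyde F5. Olefin cross‑metathesis of F5 with excess 2‑methylbut‑2‑ene using the second‑generation Grubbs catalyst RuCl2(H2IMes)(PCy3)(=CHPh) in CH2Cl2 at rt then converts the allyl group into the prenyl group of 8.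

**Further compounds**
F1 | step 6 | racemic 2,4‑cis‑5,7‑bis(tert‑butyldimethylsilyloxy)‑2‑[4‑(tert‑butyldimethylsilyloxy)‑3‑methoxy‑5‑(3‑methylbut‑2‑en‑1‑yl)phenyl]‑4‑methoxy‑6,8‑bis(3‑methylbut‑2‑en‑1‑yl)chromane | COc1cc(C2CC(OC)c3c(O[Si](C)(C)C(C)(C)C)c(CC=C(C)C)c(O[Si](C)(C)C(C)(C)C)c(CC=C(C)C)c3O2)cc(CC=C(C)C)c1O[Si](C)(C)C(C)(C)C
F2 | step 6 | racemic 5,7‑bis(tert‑butyldimethylsilyloxy)‑2‑[4‑(tert‑butyldimethylsilyloxy)‑3‑methoxy‑5‑(3‑methylbut‑2‑en‑1‑yl)phenyl]‑6,8‑bis(3‑methylbut‑2‑en‑1‑yl)chroman‑4‑ol (C4 epimer mixture) | COc1cc(C2CC(O)c3c(O[Si](C)(C)C(C)(C)C)c(CC=C(C)C)c(O[Si](C)(C)C(C)(C)C)c(CC=C(C)C)c3O2)cc(CC=C(C)C)c1O[Si](C)(C)C(C)(C)C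
F3 | step 6 | racemic 5,7‑bis(tert‑butyldimethylsilyloxy)‑2‑[4‑(tert‑butyldimethylsilyloxy)‑3‑methoxy‑5‑(3‑methylbut‑2‑en‑1‑yl)phenyl]‑6,8‑bis(3‑methylbut‑2‑en‑1‑yl)chroman‑4‑one | COc1cc(C2CC(=O)c3c(O[Si](C)(C)C(C)(C)C)c(CC=C(C)C)c(O[Si](C)(C)C(C)(C)C)c(CC=C(C)C)c3O2)cc(CC=C(C)C)c1O[Si](C)(C)C(C)(C)C
F4 | step 6 | (2R)‑5,7‑bis(tert‑butyldimethylsilyloxy)‑2‑[4‑(tert‑butyldimethylsilyloxy)‑3‑methoxy‑5‑(3‑methylbut‑2‑en‑1‑yl)phenyl]‑6,8‑bis(3‑methylbut‑2‑en‑1‑yl)chroman‑4‑one (enantiomer of 15, set aside in the resolution) | COc1cc([C@H]2CC(=O)c3c(O[Si](C)(C)C(C)(C)C)c(CC=C(C)C)c(O[Si](C)(C)C(C)(C)C)c(CC=C(C)C)c3O2)cc(CC=C(C)C)c1O[Si](C)(C)C(C)(C)C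
F0 | step 7 | none | none
F5 | step 4 | 3‑allyl‑4‑(tert‑butyldimethylsilyloxy)‑5‑methoxybenzaldehyde | COc1cc(C=O)cc(CC=C)c1O[Si](C)(C)C(C)(C)C
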